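**Retrosynthetic overview**
1. Target 16 comes from isoquinoline-5,8-quinone 14 by C7 hydroxylation and a benzilic ester 1,2-shift that contracts the six-membered carbocycle to the cyclopentenone; both carbinol centres are set in this step.
2. Quinone 14 comes from nicotinate 9 and a propionyl unit (10) by lateral acylation, Claisen ring closure and aerobic oxidation.
3. Nicotinate 9 comes from chloronicotinate 8 and dienylboronate 4 by Suzuki–Miyaura coupling.
4. Ester 8 comes from 5-bromo-2-chloropyridine (C4 methylation, then carbonylation); boronate 4 comes from (S)-2-methylbutan-1-ol (oxidation/Wittig, then boron-Wittig).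
5. Ring order: pyridine (bought), then the six-membered carbocycle (step 6), then contraction to the five-membered ring (step 7).

Assumption: (S)-2-methylbutan-1-ol of at least 99% ee is the commercial source of the side-chain stereocentre.

**Step 1**
Reactants: 1 (S)-2-methylbutan-1-ol
Product: 3 (2E,4S)-2,4-dimethylhex-2-enal, via (S)-2-methylbutanal 2 (not isolated)
Conditions: TEMPO (10 mol %), PhI(OAc)2 (1.05 equiv), CH2Cl2, rt; then Ph3P=C(Me)CHO (1.5 equiv), 40 °C
Reagents that add atoms: 2-(triphenylphosphoranylidene)propanal, CC(C=O)=P(c1ccccc1)(c1ccccc1)c1ccccc1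
Why: The base-free TEMPO/PhI(OAc)2 oxidation gives the α-chiral aldehyde without epimerisation, and the stabilised α-methyl ylide then gives the trisubstituted E-enal by Wittig olefination in the same flask; the stereocentre comes from 1 and is not touched.

**Step 2**
Reactants: 3 (2E,4S)-2,4-dimethylhex-2-enal
Product: 4 2-[(1E,3E,5S)-3,5-dimethylhepta-1,3-dien-1-yl]-4,4,5,5-tetramethyl-1,3,2-dioxaborolane
Conditions: CH2(Bpin)2 (1.2 equiv), lithium 2,2,6,6-tetramethylpiperidide (1.15 equiv), THF, 0 °C; then 3, −78 °C → rt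
Reagents that add atoms: bis(pinacolato)borylmethane, CC1(C)OB(CB2OC(C)(C)C(C)(C)O2)OC1(C)C
Why: Boron-Wittig olefination, in which the preformed LiCH(Bpin)2 adds 1,2 to the aldehyde at −78 °C faster than it can deprotonate the γ-position (so C4 is not epimerised) and B–O elimination gives the E-alkenylboronate.

**Step 3**
Reactants: 5 5-bromo-2-chloropyridine
Product: 7 5-bromo-2-chloro-4-methylpyridine, via 5-bromo-2-chloro-4-lithiopyridine 6 (not isolated)
Conditions: LiN(iPr)2 (1.05 equiv), THF, −78 °C, 45 min; MeI, −78 °C → rt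
Reagents that add atoms: iodomethane, CI
Why: Directed ortho-lithiation removes H-4 (ortho to bromine) at a temperature low enough to suppress halogen dance, and the aryllithium is methylated by MeI.

**Step 4**
Reactants: 7 5-bromo-2-chloro-4-methylpyridine
Product: 8 methyl 6-chloro-4-methylpyridine-3-carboxylate
Conditions: Pd(OAc)2 (3 mol %), dppf (4 mol %), CO (1 atm), Et3N, MeOH/DMF 1:1, 70 °C
Reagents that add atoms: carbon monoxide, [C-]#[O+]; methanol, CO
Why: Palladium-catalysed methoxycarbonylation, in which zerovalent palladium inserts into C–Br far faster than into C–Cl, and CO insertion followed by methanolysis gives the ester.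

**Step 5**
Reactants: 8 methyl 6-chloro-4-methylpyridine-3-carboxylate; 4 2-[(1E,3E,5S)-3,5-dimethylhepta-1,3-dien-1-yl]-4,4,5,5-tetramethyl-1,3,2-dioxaborolane
Product: 9 methyl 6-[(1E,3E,5S)-3,5-dimethylhepta-1,3-dien-1-yl]-4-methylpyridine-3-carboxylate
Conditions: Pd(dppf)Cl2 (3 mol %), K2CO3, 1,4-dioxane/H2O 5:1, 80 °C
Reagents that add atoms: none
Why: Suzuki–Miyaura coupling at a 2-chloropyridine activated by the para ester; the E,E geometry of the boronate is retained and the ester and the 5S centre are untouched.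

**Step 6**
Reactants: 9 methyl 6-[(1E,3E,5S)-3,5-dimethylhepta-1,3-dien-1-yl]-4-methylpyridine-3-carboxylate; 10 N-methoxy-N-methylpropanamide
Product: 14 3-[(1E,3E,5S)-3,5-dimethylhepta-1,3-dien-1-yl]-6-hydroxy-7-methylisoquinoline-5,8-dione, via lithiated ester 11 (not isolated), via keto ester 12 (not isolated), via isoquinoline-6,8-diol 13 (not isolated)
Conditions: LiN(iPr)2 (1.1 equiv), THF, −78 °C; 10, −78 → 0 °C; then NaOMe (3 equiv), MeOH, 50 °C; then O2 (1 atm), rt; aq HCl to pH 4
Reagents that add atoms: dioxygen, O=O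
Why: Lateral lithiation of the toluate-type 4-methyl group and Weinreb acylation give keto ester 12 once MeOH is added, NaOMe drives the Claisen (Dieckmann-type) closure to the aromatic 1,3-diolate 13 (six is the only ring size open to the ethyl-side enolate), and the electron-rich diolate is autoxidised at C5 to the hydroxyquinone; no stereocentre is formed and the remote 5S centre is not acidic.

**Step 7**
Reactants: 14 3-[(1E,3E,5S)-3,5-dimethylhepta-1,3-dien-1-yl]-6-hydroxy-7-methylisoquinoline-5,8-dione
Product: 16 methyl (5R,6S)-3-[(1E,3E,5S)-3,5-dimethylhepta-1,3-dien-1-yl]-5,6-dihydroxy-6-methyl-7-oxo-6,7-dihydro-5H-cyclopenta[c]pyridine-5-carboxylate, via (7R)-trione 15 (not isolated)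
Conditions: Cu(OTf)2 (10 mol %), tBu-box (12 mol %, the enantiomer that gives 15), 3-phenyl-2-(phenylsulfonyl)oxaziridine (1.3 equiv), 4 Å MS, CH2Cl2, −20 °C; then MeOH (20 equiv), Et3N (0.2 equiv), −20 → 0 °C
Reagents that add atoms: 3-phenyl-2-(phenylsulfonyl)oxaziridine, O=S(=O)(c1ccccc1)N1OC1c1ccccc1; methanol, CO
Why: Proposed new method: a catalytic asymmetric interrupted Hooker ring contraction. The acidic hydroxyquinone binds the divalent copper–bis(oxazoline) complex as its planar 5-oxo-6-oxido chelate; the tert-butyl group of the oxazoline cis to O6 blocks one face of C7, so the sulfonyloxaziridine delivers oxygen to the open face and gives (7R)-trione 15 (7R becomes 6S in the product only through the change in CIP ranking). The activated 5,6-dione then adds MeOH at C6 and the C6–C7 bond shifts to C5 (benzilic ester 1,2-shift, ring contraction with retention at the migrating carbon); in the reacting half-chair the C7 hydroxyl lies in the C8 carbonyl plane (hydrogen-bonded) and the C7 methyl is pseudo-axial, so the extruded CO2Me ends anti to the methyl and the 5R trans-diol results. Closest known reaction types: chiral Lewis-acid-catalysed enantioselective α-hydroxylation of β-keto esters with N-sulfonyloxaziridines, and the H2O2/Na2CO3 hydroxylation–benzilic acid contraction of 2-hydroxy-3-alkyl-1,4-naphthoquinones to 1,2-dihydroxy-3-oxoindane-1-carboxylic acids (first stage of the Hooker oxidation).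

**Compound list**
1 | (S)-2-methylbutan-1-ol | CC[C@H](C)CO | starting material
2 | (S)-2-methylbutanal | CC[C@H](C)C=O | intermediate (not isolated)
3 | (2E,4S)-2,4-dimethylhex-2-enal | CC[C@H](C)/C=C(C)/C=O | intermediate
4 | 2-[(1E,3E,5S)-3,5-dimethylhepta-1,3-dien-1-yl]-4,4,5,5-tetramethyl-1,3,2-dioxaborolane | CC[C@H](C)/C=C(C)/C=C/B1OC(C)(C)C(C)(C)O1 | intermediate
5 | 5-bromo-2-chloropyridine | Clc1ccc(Br)cn1 | starting material
6 | 5-bromo-2-chloro-4-lithiopyridine | Clc1cc([Li])c(Br)cn1 | intermediate (not isolated)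
7 | 5-bromo-2-chloro-4-methylpyridine | Cc1cc(Cl)ncc1Br | intermediate
8 | methyl 6-chloro-4-methylpyridine-3-carboxylate | COC(=O)c1cnc(Cl)cc1C | intermediate
9 | methyl 6-[(1E,3E,5S)-3,5-dimethylhepta-1,3-dien-1-yl]-4-methylpyridine-3-carboxylate | CC[C@H](C)/C=C(C)/C=C/c1cc(C)c(C(=O)OC)cn1 | intermediate
10 | N-methoxy-N-methylpropanamide | CCC(=O)N(C)OC | starting material
11 | methyl 6-[(1E,3E,5S)-3,5-dimethylhepta-1,3-dien-1-yl]-4-(lithiomethyl)pyridine-3-carboxylate | CC[C@H](C)/C=C(C)/C=C/c1cc(C[Li])c(C(=O)OC)cn1 | intermediate (not isolated)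
12 | methyl 6-[(1E,3E,5S)-3,5-dimethylhepta-1,3-dien-1-yl]-4-(2-oxobutyl)pyridine-3-carboxylate | CC[C@H](C)/C=C(C)/C=C/c1cc(CC(=O)CC)c(C(=O)OC)cn1 | intermediate (not isolated)
13 | 3-[(1E,3E,5S)-3,5-dimethylhepta-1,3-dien-1-yl]-7-methylisoquinoline-6,8-diol | CC[C@H](C)/C=C(C)/C=C/c1cc2cc(O)c(C)c(O)c2cn1 | intermediate (not isolated)
14 | 3-[(1E,3E,5S)-3,5-dimethylhepta-1,3-dien-1-yl]-6-hydroxy-7-methylisoquinoline-5,8-dione | CC[C@H](C)/C=C(C)/C=C/c1cc2c(cn1)C(=O)C(C)=C(O)C2=O | intermediate
15 | (7R)-3-[(1E,3E,5S)-3,5-dimethylhepta-1,3-dien-1-yl]-7-hydroxy-7-methylisoquinoline-5,6,8(7H)-trione | CC[C@H](C)/C=C(C)/C=C/c1cc2c(cn1)C(=O)[C@@](C)(O)C(=O)C2=O | intermediate (not isolated)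
16 | methyl (5R,6S)-3-[(1E,3E,5S)-3,5-dimethylhepta-1,3-dien-1-yl]-5,6-dihydroxy-6-methyl-7-oxo-6,7-dihydro-5H-cyclopenta[c]pyridine-5-carboxylate | CC[C@H](C)/C=C(C)/C=C/c1cc2c(cn1)C(=O)[C@@](C)(O)[C@@]2(O)C(=O)OC | target

**Totals**
Total steps: 7. Longest linear sequence: 5 (steps 3, 4, 5, 6, 7; the side-chain branch 1, 2, 5, 6, 7 is equally long).

**Three steps most likely to fail**

Step 7 (the proposed new step). Risks:
- The copper-bound hydroxyquinonate may be too weak a nucleophile for the oxaziridine.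
- The facial sense of the ligand is not assigned in advance and the ee is unknown.
- Methoxide-type retro-Claisen opening of 15, or retro-aldol opening of 16, would erode both new centres.

Fallback with known chemistry, setting out from 14 and coming back at 16: 14 is warmed with H2O2/Na2CO3 in dioxane/water at 60 °C (the isolable first stage of the Hooker oxidation). This hydroxylates C7 without facial control, giving 15 together with the (7S)-trione F6, neither isolated. Both contract by benzilic acid rearrangement to the (5R,6S)-hydroxy acid F7 and the (5S,6R)-hydroxy acid F8. Me3SiCHN2 in MeOH/toluene at 0 °C converts the pair into 16 and the (5S,6R)-methyl ester F9. These two are diastereomers because of the fixed 5S side-chain centre and are separated by preparative HPLC.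

Step 6. Risks:
- The lateral anion of 9 may self-condense or add to the dienylpyridine.
- The Claisen closure may stall at the enol lactone.
- The diolate may over-oxidise.

Fallback, setting out from 8 and coming back at 14 (ring built before the diene is present, coupling moved to the end): 8 is deprotonated with LiN(iPr)2 at −78 °C and acylated with 10 to give, after aqueous work-up, isolated methyl 6-chloro-4-(2-oxobutyl)pyridine-3-carboxylate F3. NaH in THF (0 °C → rt, no nucleophilic alkoxide in excess) closes it to 3-chloro-7-methylisoquinoline-6,8-diol F4 (not isolated). After a MeOH quench, air oxidises F4 to 3-chloro-6-hydroxy-7-methylisoquinoline-5,8-dione F5. Suzuki–Miyaura coupling of F5 (as its potassium salt) with 4 (Pd(dppf)Cl2, K3PO4, dioxane/H2O, 80 °C) gives 14.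

Step 1. Risks:
- The formyl ylide reacts slowly with the α-branched aldehyde.
- Heating may partly epimerise 2.
- A second homologation of 3 and the volatility of 3 can cut the yield.

Fallback, setting out from 1 and coming back at 3: 1 is oxidised as before to 2, which is olefinated at rt with ethyl 2-(triphenylphosphoranylidene)propanoate to give ethyl (2E,4S)-2,4-dimethylhex-2-enoate F1. Reduction with iBu2AlH (CH2Cl2, −78 °C) gives (2E,4S)-2,4-dimethylhex-2-en-1-ol F2, and MnO2 (CH2Cl2, rt) oxidises F2 to 3.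

**Further compounds**
F1 | step 1 | ethyl (2E,4S)-2,4-dimethylhex-2-enoate | CC[C@H](C)/C=C(C)/C(=O)OCC
F2 | step 1 | (2E,4S)-2,4-dimethylhex-2-en-1-ol | CC[C@H](C)/C=C(C)/CO
F3 | step 6 | methyl 6-chloro-4-(2-oxobutyl)pyridine-3-carboxylate | CCC(=O)Cc1cc(Cl)ncc1C(=O)OC
F4 | step 6 | 3-chloro-7-methylisoquinoline-6,8-diol | Cc1c(O)cc2cc(Cl)ncc2c1O
F5 | step 6 | 3-chloro-6-hydroxy-7-methylisoquinoline-5,8-dione | CC1=C(O)C(=O)c2cc(Cl)ncc2C1=O
F6 | step 7 | (7S)-3-[(1E,3E,5S)-3,5-dimethylhepta-1,3-dien-1-yl]-7-hydroxy-7-methylisoquinoline-5,6,8(7H)-trione | CC[C@H](C)/C=C(C)/C=C/c1cc2c(cn1)C(=O)[C@](C)(O)C(=O)C2=O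
F7 | step 7 | (5R,6S)-3-[(1E,3E,5S)-3,5-dimethylhepta-1,3-dien-1-yl]-5,6-dihydroxy-6-methyl-7-oxo-6,7-dihydro-5H-cyclopenta[c]pyridine-5-carboxylic acid | CC[C@H](C)/C=C(C)/C=C/c1cc2c(cn1)C(=O)[C@@](C)(O)[C@@]2(O)C(=O)O
F8 | step 7 | (5S,6R)-3-[(1E,3E,5S)-3,5-dimethylhepta-1,3-dien-1-yl]-5,6-dihydroxy-6-methyl-7-oxo-6,7-dihydro-5H-cyclopenta[c]pyridine-5-carboxylic acid | CC[C@H](C)/C=C(C)/C=C/c1cc2c(cn1)C(=O)[C@](C)(O)[C@]2(O)C(=O)O
F9 | step 7 | methyl (5S,6R)-3-[(1E,3E,5S)-3,5-dimethylhepta-1,3-dien-1-yl]-5,6-dihydroxy-6-methyl-7-oxo-6,7-dihydro-5H-cyclopenta[c]pyridine-5-carboxylate | CC[C@H](C)/C=C(C)/C=C/c1cc2c(cn1)C(=O)[C@](C)(O)[C@]2(O)C(=O)OC
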